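**Retrosynthetic overview** (chromenone numbering: O1, C2 with the side chain, C3, C4 carbonyl, C4a, C5 carbinol, C6, C7, C8, C8a)
- Target ⇐ the corresponding C5 ketone (bicyclic 4,5-dione) by asymmetric transfer hydrogenation, which sets C5.
- Bicyclic dione ⇐ a monocyclic 5-(bromoacetyl)-4-pyranone plus ethylene: one radical [4+2] annulation forms C6–C7 and C8–C8a and closes the carbocycle onto the finished pyranone ring.
- Enabling feature: C8a is a hydrogen-bearing β-carbon of the pyranone enone (O1–C8a=C4a–C4=O) that the C5 carbonyl activates further, C6 is α to that C5 carbonyl, and C7–C8 between them is a bare CH2–CH2, that is, ethylene.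
- Bromoacetylpyranone ⇐ acetylpyranone ⇐ diacetyl enaminone + (13Z)-octadec-13-enoyl chloride (C-acylation, then ring closure at O1); ring order: pyranone ring first, carbocycle second.

Key step: step 5

Assumption: (13Z)-octadec-13-enoic acid (cis-13-octadecenoic acid) is bought as the geometrically pure Z isomer from a lipid supplier; its C17 alkenyl residue becomes the C2 side chain unchanged.

**Step 1**
Reactants: 1 pentane-2,4-dione; 2 N,N-dimethylformamide dimethyl acetal
Product: 3 3-[(dimethylamino)methylidene]pentane-2,4-dione
Conditions: neat or toluene, 25 to 80 °C, methanol distilled off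
Reagents that add atoms: none
Why: Enaminone formation: the doubly activated methylene of the 1,3-diketone should condense with the amide acetal with loss of two molecules of methanol, a clean and general reaction.

**Step 2**
Reactants: 4 (13Z)-octadec-13-enoic acid
Product: 5 (13Z)-octadec-13-enoyl chloride
Conditions: (COCl)2, DMF (cat.), CH2Cl2, 0 to 25 °C
Reagents that add atoms: oxalyl chloride ClC(=O)C(=O)Cl
Why: Acid chloride formation through the Vilsmeier-type chloroiminium species runs at room temperature and should leave the isolated Z-alkene untouched.

**Step 3**
Reactants: 3 3-[(dimethylamino)methylidene]pentane-2,4-dione; 5 (13Z)-octadec-13-enoyl chloride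
Product: 7 5-acetyl-2-[(12Z)-heptadec-12-en-1-yl]-4H-pyran-4-one, via triketo enaminone 6 (not isolated)
Conditions: 3 (1.2 equiv), LiHMDS (2.5 equiv), THF, −78 °C; 5, −78 to −20 °C; then 2 M HCl, THF, 25 °C
Reagents that add atoms: none
Why: Enaminone-anion acylation followed by acid cyclisation, a known route to 3-acyl-4-pyranones: LiHMDS should deprotonate one acetyl methyl group of 3, Claisen-type C-acylation by 5 gives the 1,3-diketone 6, and under acid its enol oxygen adds to the aminomethylidene carbon and expels dimethylamine (addition–elimination), which leaves the ring carbon next to oxygen unsubstituted (the later C8a) and keeps the second acetyl group as the later C5 and C6.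

**Step 4**
Reactants: 7 5-acetyl-2-[(12Z)-heptadec-12-en-1-yl]-4H-pyran-4-one
Product: 9 5-(bromoacetyl)-2-[(12Z)-heptadec-12-en-1-yl]-4H-pyran-4-one, via silyl dienol ether 8 (not isolated)
Conditions: TMSCl (1.5 equiv), LiHMDS (1.1 equiv), THF, −78 °C; then NBS (1.05 equiv), −78 to 0 °C
Reagents that add atoms: N-bromosuccinimide O=C1CCC(=O)N1Br; chlorotrimethylsilane C[Si](C)(C)Cl (its silyl group stays only in intermediate 8)
Why: Regio- and chemoselective α-bromination through the silyl enol ether: kinetic deprotonation of the acetyl methyl group with in situ silylation gives dienol ether 8, which NBS should brominate at its terminal carbon far faster than it touches the isolated Z-alkene in anhydrous THF at low temperature, so that one bromine enters at the later C6.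

**Step 5**
Reactants: 9 5-(bromoacetyl)-2-[(12Z)-heptadec-12-en-1-yl]-4H-pyran-4-one; 10 ethene (ethylene)
Product: 11 2-[(12Z)-heptadec-12-en-1-yl]-7,8-dihydro-4H-chromene-4,5(6H)-dione
Conditions: fac-Ir(ppy)3 (1 mol %), ethylene (5 bar), K2HPO4 (2 equiv), degassed MeCN (0.02 M), blue LEDs (450 nm), 25 °C
Reagents that add atoms: none
Why: Proposed new method: excited fac-Ir(ppy)3 should reduce the C–Br bond of 9 to the electrophilic α-keto radical at C6, which adds to ethylene (C6–C7 bond), and the nucleophilic primary radical then formed at C8 attacks C8a, the hydrogen-bearing β-carbon of the pyranone enone that both the C4 and the C5 carbonyl activate (C8–C8a bond), to leave a radical at C4a between two carbonyl groups. Phosphate then removes the strongly acidified C8a–H and the radical anion of the product hands its electron to tetravalent iridium or to a further molecule of 9, so that the pyranone is restored and the overall change is redox-neutral with loss of HBr only. The closest known reaction types are the radical annulation of phenacyl radicals (from α-halo or α-xanthyl aryl ketones, or from aryl methyl ketones and Mn(OAc)3) with alkenes to α-tetralones and the photoredox Minisci-type alkylation of heteroarenes by α-bromocarbonyl compounds; new are the 4-pyranone C–H carbon as radical acceptor and ethylene as the two-carbon partner. The cyclohexanone ring (C4a, C5, C6, C7, C8, C8a) is closed by a 6-endo-trig radical cyclisation and no stereocenter is formed. The step needs the C6 radical to take ethylene and not the chain alkene or a second pyranone, which the large excess of ethylene under pressure and the high dilution of 9 should secure, and it needs attack at C8a and not 5-exo attack at C4a, which the polarity match of the alkyl radical with electron-poor C8a and the doubly carbonyl-stabilised product radical should secure. The triplet energy of the photocatalyst is too low to sensitise the isolated Z-alkene, so its geometry should be kept.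

**Step 6**
Reactants: 11 2-[(12Z)-heptadec-12-en-1-yl]-7,8-dihydro-4H-chromene-4,5(6H)-dione
Product: 12 (5S)-2-[(12Z)-heptadec-12-en-1-yl]-5-hydroxy-5,6,7,8-tetrahydro-4H-chromen-4-one
Conditions: RuCl(p-cymene)[(S,S)-TsDPEN] (1 mol %), HCO2H/Et3N (5:2), EtOAc, 25 °C
Reagents that add atoms: none
Why: Noyori–Ikariya asymmetric transfer hydrogenation of an aryl-type cyclic ketone: with the pyranone ring in the place of the aryl group of α-tetralone or 4-chromanone, the (S,S)-TsDPEN ruthenium hydride is expected to deliver hydride to the Re face of the C5 carbonyl and so set the S configuration, while the doubly vinylogous C4 carbonyl and the isolated Z-alkene should not be reduced.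

**Compound list**
1 | pentane-2,4-dione (acetylacetone) | CC(=O)CC(C)=O | starting material
2 | N,N-dimethylformamide dimethyl acetal | COC(OC)N(C)C | starting material
3 | 3-[(dimethylamino)methylidene]pentane-2,4-dione | CC(=O)C(=CN(C)C)C(C)=O | intermediate
4 | (13Z)-octadec-13-enoic acid | CCCC/C=C\CCCCCCCCCCCC(=O)O | starting material
5 | (13Z)-octadec-13-enoyl chloride | CCCC/C=C\CCCCCCCCCCCC(=O)Cl | intermediate
6 | (18Z)-3-[(dimethylamino)methylidene]tricos-18-ene-2,4,6-trione (triketo enaminone, not isolated) | CCCC/C=C\CCCCCCCCCCCC(=O)CC(=O)C(=CN(C)C)C(C)=O | intermediate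
7 | 5-acetyl-2-[(12Z)-heptadec-12-en-1-yl]-4H-pyran-4-one | CCCC/C=C\CCCCCCCCCCCc1cc(=O)c(C(C)=O)co1 | intermediate
8 | 2-[(12Z)-heptadec-12-en-1-yl]-5-{1-[(trimethylsilyl)oxy]ethenyl}-4H-pyran-4-one (silyl dienol ether, not isolated) | CCCC/C=C\CCCCCCCCCCCc1cc(=O)c(C(=C)O[Si](C)(C)C)co1 | intermediate
9 | 5-(bromoacetyl)-2-[(12Z)-heptadec-12-en-1-yl]-4H-pyran-4-one | CCCC/C=C\CCCCCCCCCCCc1cc(=O)c(C(=O)CBr)co1 | intermediate
10 | ethene (ethylene) | C=C | starting material
11 | 2-[(12Z)-heptadec-12-en-1-yl]-7,8-dihydro-4H-chromene-4,5(6H)-dione | CCCC/C=C\CCCCCCCCCCCc1cc(=O)c2c(o1)CCCC2=O | intermediate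
12 | (5S)-2-[(12Z)-heptadec-12-en-1-yl]-5-hydroxy-5,6,7,8-tetrahydro-4H-chromen-4-one | CCCC/C=C\CCCCCCCCCCCc1cc(=O)c2c(o1)CCC[C@@H]2O | target

**Step count:** 6 steps in total; the longest linear sequence is 5 steps (steps 2, 3, 4, 5, 6 from acid 4, or steps 1, 3, 4, 5, 6 from diketone 1).

**Steps most likely to fail**

Step 5 (the proposed new method). The primary radical at C8 may be intercepted before it closes onto C8a, by bromine-atom transfer from 9, by a second ethylene or by hydrogen abstraction. The ring-closed radical may also be reduced instead of rearomatised, so that open-chain or dihydro products would dominate. The fallback uses known chemistry and closes the pyranone at the ring oxygen instead. It sets out from acid chloride 5 and purchased 2-acetylcyclohexane-1,3-dione (CC(=O)C1C(=O)CCCC1=O). The polyanion of that triketone (LiHMDS, 3.2 equiv, THF, −78 °C) is acylated by 5 at the acetyl methyl carbon, a Claisen-type acylation as in the chromone synthesis from ortho-hydroxyacetophenones, to give 2-[(15Z)-3-oxoicos-15-enoyl]cyclohexane-1,3-dione F1. Acid cyclodehydration of F1 (TFA, CH2Cl2, 25 °C) then closes the pyranone ring and returns to the route at dione 11.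

Step 4. The lithium enolate or the amide base may add in conjugate fashion to the unsubstituted ring carbon next to oxygen of another pyranone before silylation, or deprotonation and bromination may stray to the side-chain carbon next to the ring. The fallback gives up enolate chemistry. It sets out from acetylpyranone 7 and brominates its enol directly with phenyltrimethylammonium tribromide in THF at 0 °C, a base-free electrophilic bromination known to take ketones in the presence of isolated alkenes. It returns to the route at bromoketone 9 and makes no new compound (F0).

Step 6. Facial selectivity may be poor, because the pyranone ring with its neighbouring C4 carbonyl may not play the part of the aryl group, and the vinylogous-ester character of the C5 carbonyl may slow the hydride transfer. The fallback sets out from dione 11. NaBH4 in MeOH at 0 °C should reduce only the C5 ketone to racemic 2-[(12Z)-heptadec-12-en-1-yl]-5-hydroxy-5,6,7,8-tetrahydro-4H-chromen-4-one F2. Kinetic resolution of F2 with Candida antarctica lipase B and vinyl acetate, which acylates the R enantiomer of 1-tetralol-type alcohols, should give (5R)-2-[(12Z)-heptadec-12-en-1-yl]-4-oxo-5,6,7,8-tetrahydro-4H-chromen-5-yl acetate F3. The S alcohol is left unreacted and is separated by chromatography; it is target 12.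

**Further compounds**
F1 | step 5 | 2-[(15Z)-3-oxoicos-15-enoyl]cyclohexane-1,3-dione | CCCC/C=C\CCCCCCCCCCCC(=O)CC(=O)C1C(=O)CCCC1=O
F0 | step 4 | none | none
F2 | step 6 | racemic 2-[(12Z)-heptadec-12-en-1-yl]-5-hydroxy-5,6,7,8-tetrahydro-4H-chromen-4-one | CCCC/C=C\CCCCCCCCCCCc1cc(=O)c2c(o1)CCCC2O
F3 | step 6 | (5R)-2-[(12Z)-heptadec-12-en-1-yl]-4-oxo-5,6,7,8-tetrahydro-4H-chromen-5-yl acetate | CCCC/C=C\CCCCCCCCCCCc1cc(=O)c2c(o1)CCC[C@H]2OC(C)=O
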